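**Plan** (labdane numbering: decalin C1–C10, side chain C11–C16, carboxyl carbon C17)

- Retrosynthesis cuts the C15 acetate and the C8–C17 bond (enol triflate carbonylation), then C13=C14 (Horner–Wadsworth–Emmons) and C9–C11 (B-alkyl Suzuki), leading back to a trans-decalone with its ketone at C9.
- Enabling feature: ring B, with oxygen at C9 next to the methyl-bearing C10, is a masked 2-methylphenol. Cutting C1–C10 opens ring A to a phenol whose ortho carbon C10 is alkylated by a C1–C3 allyl arm hung on the gem-dimethyl carbon C4 at C5.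
- The arene is cut at C5–C4 (α-arylation of isobutyronitrile) and at C2=C3 (Z-selective olefination).
- Forward: the benzene ring becomes ring B, ring A closes in the dearomatising allylation, the chain is joined at C9 and then grown at C13.
- Stereochemistry: C10 from the chiral palladium catalyst; C5 (hydrogenation) and C9 (hydroboration) anti to the C10 methyl group; 13E from the olefination.

Key step: step 10

Assumption: which antipode of the Trost-type ligand delivers the (S)-configured C10 cannot be predicted for this new ring closure; the (R,R) ligand is written and the (S,S) ligand would be taken if the sense proves opposite.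

**Step 1**
Reactants: 1 1-bromo-3-methoxy-2-methylbenzene; 2 isobutyronitrile
Product: 3 2-(3-methoxy-2-methylphenyl)-2-methylpropanenitrile
Conditions: Pd(OAc)2 (2 mol %), rac-BINAP (2.4 mol %), NaN(SiMe3)2, toluene, 100 °C
Reagents that add atoms: none
Why: Palladium-catalysed α-arylation of a secondary nitrile (Hartwig type), in which the sodium keteniminate transmetalates to the arylpalladium bromide and reductive elimination forms the C5–C4 bond and the quaternary carbon; a mono-ortho-substituted aryl bromide lies within the usual scope.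

**Step 2**
Reactants: 3 2-(3-methoxy-2-methylphenyl)-2-methylpropanenitrile
Product: 4 2-(6-chloro-3-methoxy-2-methylphenyl)-2-methylpropanenitrile
Conditions: N-chlorosuccinimide (1.05 equiv), (CF3)2CHOH, rt
Reagents that add atoms: N-chlorosuccinimide, O=C1CCC(=O)N1Cl
Why: Electrophilic aromatic chlorination para to the methoxy group: the ortho carbon C8 is screened because the C10 methyl group turns the O–CH3 bond towards it, and chlorinating at the nitrile stage keeps the arm next to C6 as small as possible.

**Step 3**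
Reactants: 4 2-(6-chloro-3-methoxy-2-methylphenyl)-2-methylpropanenitrile
Product: 5 2-(6-chloro-3-hydroxy-2-methylphenyl)-2-methylpropanenitrile
Conditions: BBr3 (2.5 equiv), CH2Cl2, −78 → 0 °C; then H2O
Reagents that add atoms: none
Why: Lewis-acid cleavage of the aryl methyl ether by BBr3 (bromide attacks the methyl group of the boron–ether complex), done while no acid-sensitive allylic group is present; nitrile and aryl chloride should survive.

**Step 4**
Reactants: 5 2-(6-chloro-3-hydroxy-2-methylphenyl)-2-methylpropanenitrile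
Product: 6 2-{3-[(tert-butyldimethylsilyl)oxy]-6-chloro-2-methylphenyl}-2-methylpropanenitrile
Conditions: TBSCl, imidazole, DMF, rt
Reagents that add atoms: tert-butyldimethylsilyl chloride, CC(C)(C)[Si](C)(C)Cl
Why: Imidazole-promoted silylation masks the phenol through the hydride reductions, the olefination and the carbonate formation, and the silyl ether can later be cleaved by fluoride without harm to an allylic carbonate.

**Step 5**
Reactants: 6 2-{3-[(tert-butyldimethylsilyl)oxy]-6-chloro-2-methylphenyl}-2-methylpropanenitrile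
Product: 8 2-{3-[(tert-butyldimethylsilyl)oxy]-6-chloro-2-methylphenyl}-2-methylpropanal, via aluminium aldimine 7 (not isolated)
Conditions: i-Bu2AlH (1.5 equiv), toluene, −78 → 0 °C; then aq. KNaC4H4O6, dilute HCl
Reagents that add atoms: water, O
Why: Partial reduction of the nitrile by i-Bu2AlH gives the N-aluminoaldimine, which is not reduced further at low temperature and is hydrolysed to the aldehyde on work-up; aryl silyl ether and aryl chloride are not affected.

**Step 6**
Reactants: 8 2-{3-[(tert-butyldimethylsilyl)oxy]-6-chloro-2-methylphenyl}-2-methylpropanal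
Product: 9 methyl (Z)-4-{3-[(tert-butyldimethylsilyl)oxy]-6-chloro-2-methylphenyl}-4-methylpent-2-enoate
Conditions: (CF3CH2O)2P(O)CH2CO2Me, KN(SiMe3)2, 18-crown-6, THF, −78 °C
Reagents that add atoms: methyl bis(2,2,2-trifluoroethyl)phosphonoacetate, COC(=O)CP(=O)(OCC(F)(F)F)OCC(F)(F)F
Why: Still–Gennari variant of the Horner–Wadsworth–Emmons reaction: with the electron-poor phosphonate and a dissociated potassium counter-ion, elimination from the kinetic adduct outruns its equilibration, which should give the (Z)-enoate (C2=C3) even from this hindered, non-enolisable aldehyde.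

**Step 7**
Reactants: 9 methyl (Z)-4-{3-[(tert-butyldimethylsilyl)oxy]-6-chloro-2-methylphenyl}-4-methylpent-2-enoate
Product: 10 (Z)-4-{3-[(tert-butyldimethylsilyl)oxy]-6-chloro-2-methylphenyl}-4-methylpent-2-en-1-ol
Conditions: i-Bu2AlH (2.5 equiv), CH2Cl2, −78 °C; then aq. KNaC4H4O6
Reagents that add atoms: none
Why: i-Bu2AlH reduces the conjugated ester by 1,2-addition to the allylic alcohol without conjugate reduction, so the (Z)-geometry is kept.

**Step 8**
Reactants: 10 (Z)-4-{3-[(tert-butyldimethylsilyl)oxy]-6-chloro-2-methylphenyl}-4-methylpent-2-en-1-ol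
Product: 11 (Z)-4-{3-[(tert-butyldimethylsilyl)oxy]-6-chloro-2-methylphenyl}-4-methylpent-2-en-1-yl methyl carbonate
Conditions: ClCO2Me, pyridine, CH2Cl2, 0 °C
Reagents that add atoms: methyl chloroformate, COC(=O)Cl
Why: Acylation of the primary allylic alcohol with a chloroformate installs the carbonate leaving group, which on ionisation releases methoxide as internal base; the phenol is still silylated, so only one hydroxyl can react.

**Step 9**
Reactants: 11 (Z)-4-{3-[(tert-butyldimethylsilyl)oxy]-6-chloro-2-methylphenyl}-4-methylpent-2-en-1-yl methyl carbonate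
Product: 12 (Z)-4-(6-chloro-3-hydroxy-2-methylphenyl)-4-methylpent-2-en-1-yl methyl carbonate
Conditions: Bu4NF (1.1 equiv), AcOH (1.2 equiv), THF, 0 °C
Reagents that add atoms: none
Why: Fluoride-induced cleavage of the aryl silyl ether, buffered with acetic acid so that the phenol and not the phenolate is released and the allylic carbonate is left alone.

**Step 10**
Reactants: 12 (Z)-4-(6-chloro-3-hydroxy-2-methylphenyl)-4-methylpent-2-en-1-yl methyl carbonate
Product: 13 (S)-4-chloro-5,5,8a-trimethyl-8,8a-dihydronaphthalen-1(5H)-one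
Conditions: Pd2(dba)3·CHCl3 (2.5 mol %), (R,R)-DACH-phenyl Trost ligand (7.5 mol %), CH2Cl2 (0.02 M, degassed), rt
Reagents that add atoms: none
Why: Proposed new method: zerovalent palladium ionises the (Z)-allylic carbonate with loss of CO2, the methoxide set free deprotonates the phenol, and the ortho carbon C10 of the phenolate attacks the unsubstituted terminus C1 of the anti-configured allyl complex of divalent palladium on the face away from the metal. The closest known reaction type is the palladium-catalysed intramolecular asymmetric allylic dearomatisation of phenols with Trost-type diphosphines, which so far closes rings that carry the vinyl group outside the ring. Ring A is closed in a six-membered mode in which all three allyl carbons become ring atoms (new C1–C10 bond, cis C2=C3 alkene inside the ring), a mode open only to the anti allyl geometry that the (Z)-alkene delivers and that should persist because syn–anti exchange would need palladium sigma-bonded to the neopentyl-like C3. The one new stereocentre, quaternary C10, is controlled by the chiral ligand, which must tell apart the two faces of the planar phenolate. The step needs C10 attack over para-carbon attack and O-alkylation: chlorine at C6 blocks the para carbon, O-alkylation would require an eight-membered ring, and the C10 methyl and C6 chlorine on either side of the C4 gem-dimethyl carbon (gem-dialkyl effect) hold the allyl arm above the ring face at C10. Because C10 bears a methyl group the product cannot rearomatise and should stay as the cyclohexa-2,4-dienone, which is hydrogenated without storage.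

**Step 11**
Reactants: 13 (S)-4-chloro-5,5,8a-trimethyl-8,8a-dihydronaphthalen-1(5H)-one
Product: 14 (4aS,8aS)-5,5,8a-trimethyloctahydronaphthalen-1(2H)-one
Conditions: H2 (1 → 4 atm), Pd/C (10 wt %), Et3N (1.5 equiv), EtOAc, rt
Reagents that add atoms: none
Why: Heterogeneous hydrogenation with hydrogenolysis: the C2=C3 and C7=C8 alkenes are saturated, the vinylic C–Cl bond is cleaved (Et3N takes up HCl) and the remaining C5=C6 alkene is reduced from the α face, opposite the axial methyl groups on C10 and C4, which should place C5–H anti to the C10 methyl group (trans-decalin).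

**Step 12**
Reactants: 14 (4aS,8aS)-5,5,8a-trimethyloctahydronaphthalen-1(2H)-one
Product: 15 (4aS,8aS)-5,5,8a-trimethyl-3,4,4a,5,6,7,8,8a-octahydronaphthalen-1-yl trifluoromethanesulfonate
Conditions: KN(SiMe3)2, THF, −78 °C; PhNTf2, −78 → 0 °C
Reagents that add atoms: N-phenylbis(trifluoromethanesulfonimide), O=S(=O)(N(c1ccccc1)S(=O)(=O)C(F)(F)F)C(F)(F)F
Why: Enol triflate formation: C8 is the only enolisable position of the C9 ketone because C10 is quaternary, so deprotonation and O-sulfonylation can give only the C8=C9 triflate.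

**Step 13**
Reactants: 15 (4aS,8aS)-5,5,8a-trimethyl-3,4,4a,5,6,7,8,8a-octahydronaphthalen-1-yl trifluoromethanesulfonate; 16 2-methyl-2-vinyl-1,3-dioxolane
Product: 18 2-methyl-2-{2-[(4aS,8aS)-5,5,8a-trimethyl-3,4,4a,5,6,7,8,8a-octahydronaphthalen-1-yl]ethyl}-1,3-dioxolane, via B-alkyl-9-BBN 17 (not isolated)
Conditions: 16, 9-BBN-H, THF, 0 °C → rt; then 15, PdCl2(dppf) (5 mol %), Cs2CO3, DMF/THF/H2O, 50 °C
Reagents that add atoms: none
Why: B-alkyl Suzuki–Miyaura coupling: anti-Markovnikov hydroboration of the vinyl dioxolane gives a primary alkylborane that, activated by base, transmetalates to the alkenylpalladium triflate and forms the C9–C11 bond; the side chain is brought in as a masked methyl ketone so that no second alkene competes in the next step.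

**Step 14**
Reactants: 18 2-methyl-2-{2-[(4aS,8aS)-5,5,8a-trimethyl-3,4,4a,5,6,7,8,8a-octahydronaphthalen-1-yl]ethyl}-1,3-dioxolane
Product: 20 (1R,2R,4aS,8aS)-1-[2-(2-methyl-1,3-dioxolan-2-yl)ethyl]-5,5,8a-trimethyldecahydronaphthalen-2-ol, via alkylborane 19 (not isolated)
Conditions: BH3·THF (3 equiv), THF, 0 °C → rt; then NaOH, H2O2, 0 °C → rt
Reagents that add atoms: hydrogen peroxide, OO
Why: Hydroboration–oxidation: borane adds syn across the trisubstituted C8=C9 alkene from the α face, away from the axial C10 methyl group, with boron on the less substituted C8, so that C9 receives its hydrogen on the α face (side chain β and equatorial, as in the target) and oxidation with retention gives the C8 alcohol.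

**Step 15**
Reactants: 20 (1R,2R,4aS,8aS)-1-[2-(2-methyl-1,3-dioxolan-2-yl)ethyl]-5,5,8a-trimethyldecahydronaphthalen-2-ol
Product: 21 (1R,4aS,8aS)-1-[2-(2-methyl-1,3-dioxolan-2-yl)ethyl]-5,5,8a-trimethyloctahydronaphthalen-2(1H)-one
Conditions: Dess–Martin periodinane, NaHCO3, CH2Cl2, rt
Reagents that add atoms: none
Why: Dess–Martin oxidation of the secondary alcohol to the C8 ketone under buffered conditions; the C9 side chain already sits in the more stable equatorial position, so enolisation cannot erode it.

**Step 16**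
Reactants: 21 (1R,4aS,8aS)-1-[2-(2-methyl-1,3-dioxolan-2-yl)ethyl]-5,5,8a-trimethyloctahydronaphthalen-2(1H)-one
Product: 23 (1R,4aS,8aS)-5,5,8a-trimethyl-1-(3-oxobutyl)-1,4,4a,5,6,7,8,8a-octahydronaphthalen-2-yl trifluoromethanesulfonate, via ketal triflate 22 (not isolated)
Conditions: LiN(i-Pr)2, THF, −78 °C; PhNTf2, −78 → 0 °C; then 1 M HCl, THF, rt
Reagents that add atoms: N-phenylbis(trifluoromethanesulfonimide), O=S(=O)(N(c1ccccc1)S(=O)(=O)C(F)(F)F)C(F)(F)F; water, O
Why: Kinetic deprotonation by the hindered amide base occurs at the C7 methylene and not at the shielded C9 methine, the enolate is trapped as the C7=C8 enol triflate, and aqueous acid then hydrolyses the dioxolane to the methyl ketone while the triflate is stable to it.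

**Step 17**
Reactants: 23 (1R,4aS,8aS)-5,5,8a-trimethyl-1-(3-oxobutyl)-1,4,4a,5,6,7,8,8a-octahydronaphthalen-2-yl trifluoromethanesulfonate
Product: 24 ethyl (E)-3-methyl-5-[(1R,4aS,8aS)-5,5,8a-trimethyl-2-{[(trifluoromethyl)sulfonyl]oxy}-1,4,4a,5,6,7,8,8a-octahydronaphthalen-1-yl]pent-2-enoate
Conditions: (i-PrO)2P(O)CH2CO2Et, NaH, THF, 0 → 40 °C
Reagents that add atoms: ethyl 2-(diisopropoxyphosphoryl)acetate, CCOC(=O)CP(=O)(OC(C)C)OC(C)C
Why: Horner–Wadsworth–Emmons olefination of the methyl ketone, with the bulky diisopropyl phosphonate chosen to favour the (E)-enoate (C12 chain trans to the ester); any minor (Z)-isomer is to be removed by chromatography, and the enol triflate is inert to the stabilised carbanion.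

**Step 18**
Reactants: 24 ethyl (E)-3-methyl-5-[(1R,4aS,8aS)-5,5,8a-trimethyl-2-{[(trifluoromethyl)sulfonyl]oxy}-1,4,4a,5,6,7,8,8a-octahydronaphthalen-1-yl]pent-2-enoate
Product: 25 (1R,4aS,8aS)-1-[(E)-5-hydroxy-3-methylpent-3-en-1-yl]-5,5,8a-trimethyl-1,4,4a,5,6,7,8,8a-octahydronaphthalen-2-yl trifluoromethanesulfonate
Conditions: i-Bu2AlH (2.5 equiv), CH2Cl2, −78 °C; then aq. KNaC4H4O6
Reagents that add atoms: none
Why: 1,2-Reduction of the conjugated ester to the allylic alcohol with i-Bu2AlH at low temperature, conditions that leave an enol triflate and the alkene geometry untouched.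

**Step 19**
Reactants: 25 (1R,4aS,8aS)-1-[(E)-5-hydroxy-3-methylpent-3-en-1-yl]-5,5,8a-trimethyl-1,4,4a,5,6,7,8,8a-octahydronaphthalen-2-yl trifluoromethanesulfonate
Product: 26 (1R,4aS,8aS)-1-[(E)-5-hydroxy-3-methylpent-3-en-1-yl]-5,5,8a-trimethyl-1,4,4a,5,6,7,8,8a-octahydronaphthalene-2-carboxylic acid
Conditions: Pd(OAc)2 (10 mol %), dppf (20 mol %), CO (1 atm), Et3N, DMF/H2O, 60 °C; then dilute HCl
Reagents that add atoms: carbon monoxide, [C-]#[O+]; water, O
Why: Palladium-catalysed hydroxycarbonylation of an enol triflate (oxidative addition, CO insertion, capture of the acylpalladium species by water) gives the C8 carboxylic acid with the C7=C8 alkene fixed in place; it is run before acetylation because a free allylic alcohol, unlike an allylic acetate, is not ionised by the catalyst.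

**Step 20**
Reactants: 26 (1R,4aS,8aS)-1-[(E)-5-hydroxy-3-methylpent-3-en-1-yl]-5,5,8a-trimethyl-1,4,4a,5,6,7,8,8a-octahydronaphthalene-2-carboxylic acid
Product: 27 (1R,4aS,8aS)-1-[(E)-5-acetoxy-3-methylpent-3-en-1-yl]-5,5,8a-trimethyl-1,4,4a,5,6,7,8,8a-octahydronaphthalene-2-carboxylic acid (CNP0395334.2)
Conditions: Ac2O (1.5 equiv), pyridine, DMAP (cat.), CH2Cl2, 0 °C → rt; aqueous work-up
Reagents that add atoms: acetic anhydride, CC(=O)OC(C)=O
Why: DMAP-catalysed acetylation of the primary allylic alcohol; any mixed anhydride formed at the hindered carboxylic acid is hydrolysed back during aqueous work-up, so the acid needs no protection.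

**Compound list**

1 | 1-bromo-3-methoxy-2-methylbenzene | COc1cccc(Br)c1C | starting material
2 | isobutyronitrile | CC(C)C#N | starting material
3 | 2-(3-methoxy-2-methylphenyl)-2-methylpropanenitrile | COc1cccc(C(C)(C)C#N)c1C | intermediate
4 | 2-(6-chloro-3-methoxy-2-methylphenyl)-2-methylpropanenitrile | COc1ccc(Cl)c(C(C)(C)C#N)c1C | intermediate
5 | 2-(6-chloro-3-hydroxy-2-methylphenyl)-2-methylpropanenitrile | Cc1c(O)ccc(Cl)c1C(C)(C)C#N | intermediate
6 | 2-{3-[(tert-butyldimethylsilyl)oxy]-6-chloro-2-methylphenyl}-2-methylpropanenitrile | Cc1c(O[Si](C)(C)C(C)(C)C)ccc(Cl)c1C(C)(C)C#N | intermediate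
7 | N-(diisobutylalumanyl)-2-{3-[(tert-butyldimethylsilyl)oxy]-6-chloro-2-methylphenyl}-2-methylpropan-1-imine (aluminium aldimine, not isolated) | CC(C)C[Al](CC(C)C)N=CC(C)(C)c1c(Cl)ccc(O[Si](C)(C)C(C)(C)C)c1C | intermediate
8 | 2-{3-[(tert-butyldimethylsilyl)oxy]-6-chloro-2-methylphenyl}-2-methylpropanal | O=CC(C)(C)c1c(Cl)ccc(O[Si](C)(C)C(C)(C)C)c1C | intermediate
9 | methyl (Z)-4-{3-[(tert-butyldimethylsilyl)oxy]-6-chloro-2-methylphenyl}-4-methylpent-2-enoate | COC(=O)/C=C\C(C)(C)c1c(Cl)ccc(O[Si](C)(C)C(C)(C)C)c1C | intermediate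
10 | (Z)-4-{3-[(tert-butyldimethylsilyl)oxy]-6-chloro-2-methylphenyl}-4-methylpent-2-en-1-ol | OC/C=C\C(C)(C)c1c(Cl)ccc(O[Si](C)(C)C(C)(C)C)c1C | intermediate
11 | (Z)-4-{3-[(tert-butyldimethylsilyl)oxy]-6-chloro-2-methylphenyl}-4-methylpent-2-en-1-yl methyl carbonate | COC(=O)OC/C=C\C(C)(C)c1c(Cl)ccc(O[Si](C)(C)C(C)(C)C)c1C | intermediate
12 | (Z)-4-(6-chloro-3-hydroxy-2-methylphenyl)-4-methylpent-2-en-1-yl methyl carbonate | COC(=O)OC/C=C\C(C)(C)c1c(Cl)ccc(O)c1C | intermediate
13 | (S)-4-chloro-5,5,8a-trimethyl-8,8a-dihydronaphthalen-1(5H)-one | O=C1C=CC(Cl)=C2C(C)(C)C=CC[C@]12C | intermediate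
14 | (4aS,8aS)-5,5,8a-trimethyloctahydronaphthalen-1(2H)-one | O=C1CCC[C@H]2C(C)(C)CCC[C@]12C | intermediate
15 | (4aS,8aS)-5,5,8a-trimethyl-3,4,4a,5,6,7,8,8a-octahydronaphthalen-1-yl trifluoromethanesulfonate | O=S(=O)(OC1=CCC[C@H]2C(C)(C)CCC[C@]12C)C(F)(F)F | intermediate
16 | 2-methyl-2-vinyl-1,3-dioxolane | C=CC1(C)OCCO1 | starting material
17 | 9-[2-(2-methyl-1,3-dioxolan-2-yl)ethyl]-9-borabicyclo[3.3.1]nonane (not isolated) | CC1(CCB2C3CCCC2CCC3)OCCO1 | intermediate
18 | 2-methyl-2-{2-[(4aS,8aS)-5,5,8a-trimethyl-3,4,4a,5,6,7,8,8a-octahydronaphthalen-1-yl]ethyl}-1,3-dioxolane | CC1(CCC2=CCC[C@H]3C(C)(C)CCC[C@]23C)OCCO1 | intermediate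
19 | {1-[2-(2-methyl-1,3-dioxolan-2-yl)ethyl]-5,5,8a-trimethyldecahydronaphthalen-2-yl}borane, boron at C8 and hydrogen at C9 on the α face, configuration as in 20 (not isolated) | CC1(CC[C@H]2[C@H](B)CC[C@H]3C(C)(C)CCC[C@]23C)OCCO1 | intermediate
20 | (1R,2R,4aS,8aS)-1-[2-(2-methyl-1,3-dioxolan-2-yl)ethyl]-5,5,8a-trimethyldecahydronaphthalen-2-ol | CC1(CC[C@H]2[C@H](O)CC[C@H]3C(C)(C)CCC[C@]23C)OCCO1 | intermediate
21 | (1R,4aS,8aS)-1-[2-(2-methyl-1,3-dioxolan-2-yl)ethyl]-5,5,8a-trimethyloctahydronaphthalen-2(1H)-one | CC1(CC[C@H]2C(=O)CC[C@H]3C(C)(C)CCC[C@]23C)OCCO1 | intermediate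
22 | (1R,4aS,8aS)-1-[2-(2-methyl-1,3-dioxolan-2-yl)ethyl]-5,5,8a-trimethyl-1,4,4a,5,6,7,8,8a-octahydronaphthalen-2-yl trifluoromethanesulfonate (not isolated) | CC1(CC[C@H]2C(OS(=O)(=O)C(F)(F)F)=CC[C@H]3C(C)(C)CCC[C@]23C)OCCO1 | intermediate
23 | (1R,4aS,8aS)-5,5,8a-trimethyl-1-(3-oxobutyl)-1,4,4a,5,6,7,8,8a-octahydronaphthalen-2-yl trifluoromethanesulfonate | CC(=O)CC[C@H]1C(OS(=O)(=O)C(F)(F)F)=CC[C@H]2C(C)(C)CCC[C@]12C | intermediate
24 | ethyl (E)-3-methyl-5-[(1R,4aS,8aS)-5,5,8a-trimethyl-2-{[(trifluoromethyl)sulfonyl]oxy}-1,4,4a,5,6,7,8,8a-octahydronaphthalen-1-yl]pent-2-enoate | CCOC(=O)/C=C(\C)CC[C@H]1C(OS(=O)(=O)C(F)(F)F)=CC[C@H]2C(C)(C)CCC[C@]12C | intermediate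
25 | (1R,4aS,8aS)-1-[(E)-5-hydroxy-3-methylpent-3-en-1-yl]-5,5,8a-trimethyl-1,4,4a,5,6,7,8,8a-octahydronaphthalen-2-yl trifluoromethanesulfonate | OC/C=C(\C)CC[C@H]1C(OS(=O)(=O)C(F)(F)F)=CC[C@H]2C(C)(C)CCC[C@]12C | intermediate
26 | (1R,4aS,8aS)-1-[(E)-5-hydroxy-3-methylpent-3-en-1-yl]-5,5,8a-trimethyl-1,4,4a,5,6,7,8,8a-octahydronaphthalene-2-carboxylic acid | OC/C=C(\C)CC[C@H]1C(C(=O)O)=CC[C@H]2C(C)(C)CCC[C@]12C | intermediate
27 | (1R,4aS,8aS)-1-[(E)-5-acetoxy-3-methylpent-3-en-1-yl]-5,5,8a-trimethyl-1,4,4a,5,6,7,8,8a-octahydronaphthalene-2-carboxylic acid (CNP0395334.2) | CC(=O)OC/C=C(\C)CC[C@H]1C(C(=O)O)=CC[C@H]2C(C)(C)CCC[C@]12C | target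

**Step count**

Total: 20 steps. Longest linear sequence: 20 steps (1 → 27); dioxolane 16 is bought.

**Steps most likely to fail**

1. Step 10 (the proposed new method). What may go wrong: ionisation without ring closure (the strained anti allyl complex is diverted to intermolecular O-allylation or decomposes), re-ionisation of the dienone by the catalyst, or poor discrimination of the two phenolate faces. The fallback uses no palladium and sets out from alcohol 10. Appel bromination (CBr4, PPh3, CH2Cl2, 0 °C) should give (Z)-1-bromo-4-{3-[(tert-butyldimethylsilyl)oxy]-6-chloro-2-methylphenyl}-4-methylpent-2-ene F1. Bu4NF in THF then frees the phenolate, which closes ring A by the classical intramolecular ortho-C-alkylation of a phenolate (SN2 at the primary allylic bromide; para carbon blocked, O-alkylation would need an eight-membered ring) to racemic 4-chloro-5,5,8a-trimethyl-8,8a-dihydronaphthalen-1(5H)-one F2. Preparative chromatography on a chiral stationary phase separates the enantiomers, and the (S)-enantiomer is 13, where the route is rejoined.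

2. Step 11. What may go wrong: poor facial selectivity when the hindered C5=C6 alkene is reduced on the metal surface (cis-fused decalone), or stalling at that alkene. The fallback sets out from 13. The Pd/C hydrogenation is run at 1 atm with Et3N and stopped once the two unhindered alkenes and the C–Cl bond have reacted, to give (S)-5,5,8a-trimethyl-3,5,6,7,8,8a-hexahydronaphthalen-1(2H)-one F3. The remaining alkene is then reduced by radical hydrogen-atom-transfer hydrogenation (Mn(dpm)3, PhSiH3, t-BuOOH, i-PrOH, rt), in which the tertiary C5 radical accepts hydrogen to give the thermodynamically preferred trans ring fusion. This returns to 14.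

3. Step 2. What may go wrong: chlorination at the unhindered ortho carbon C8 instead of at C6 next to the quaternary carbon. The fallback sets out from 1 and chlorinates before the quaternary carbon exists. N-Chlorosuccinimide in (CF3)2CHOH should react para to the methoxy group, next to the small bromine, to give 2-bromo-1-chloro-4-methoxy-3-methylbenzene F4. Palladium-catalysed decarboxylative cyanomethylation with potassium cyanoacetate ([Pd(C3H5)Cl]2, S-Phos, mesitylene, 140 °C) replaces bromine selectively and gives 2-(6-chloro-3-methoxy-2-methylphenyl)acetonitrile F5. Double C-methylation (NaH, MeI, DMF) builds the quaternary carbon and returns to 4, so that compound 3 is bypassed.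

**Further compounds**

F1 | step 10 | (Z)-1-bromo-4-{3-[(tert-butyldimethylsilyl)oxy]-6-chloro-2-methylphenyl}-4-methylpent-2-ene | BrC/C=C\C(C)(C)c1c(Cl)ccc(O[Si](C)(C)C(C)(C)C)c1C
F2 | step 10 | rac-4-chloro-5,5,8a-trimethyl-8,8a-dihydronaphthalen-1(5H)-one | O=C1C=CC(Cl)=C2C(C)(C)C=CCC12C
F3 | step 11 | (S)-5,5,8a-trimethyl-3,5,6,7,8,8a-hexahydronaphthalen-1(2H)-one | O=C1CCC=C2C(C)(C)CCC[C@]12C
F4 | step 2 | 2-bromo-1-chloro-4-methoxy-3-methylbenzene | COc1ccc(Cl)c(Br)c1C
F5 | step 2 | 2-(6-chloro-3-methoxy-2-methylphenyl)acetonitrile | COc1ccc(Cl)c(CC#N)c1C
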